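**Plan**

- Retrosynthesis: the three benzyl ethers and the two outer butyryl C–C bonds are removed first. Each outer ring (C1 acyl-bearing, C2/C4/C6 oxygenated, C3 gem-dimethyl, C5 bridge-bearing) is then cut at C4–C5 and C6–C1 into 3-ethoxy-4,4-dimethylcyclobutenone and an arylmethyl ynol ether.
- Further back, the two propargylic CH2–C(sp) bonds, the two ring A–CH2 bonds (as formyl groups) and the ring A–butyryl bond lead to phloroglucinol. The cyclobutenone comes from dimethylketene and ethoxyacetylene.
- Forward: aromatic ring A is fully substituted first (steps 1–6). Both non-aromatic rings B and B' then close together in one thermal cascade (step 8). Hydrolysis, C-butyrylation and debenzylation finish the synthesis (steps 9–11).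
- Enabling feature: in each outer ring the oxygens alternate (C2, C4, C6) and the quaternary C3 lies between C2 and C4. A dimethyl-terminated vinylketene and an alkoxyalkyne deliver exactly this pattern, and C3 stops the annulation at the dienone instead of a phenol.
- Stereochemistry: the target has no stereocentre; the only stereocentres on the way are transient and are erased inside the cascade.

Key step: step 8

Assumption: the enolised triketone rings of 20–23 (and of F1, F2 and F8) equilibrate rapidly between tautomers; each compound is written as one tautomer, 23 in the form of the target SMILES.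

**Route**

Step 1
Reactants: 1 phloroglucinol
Product: 3 2,4-diformylphloroglucinol, via bis(iminium) salt 2 (not isolated)
Conditions: POCl3 (2.5 equiv), DMF, 1,4-dioxane, 0 °C to rt; then H2O
Reagents that add atoms: N,N-dimethylformamide, CN(C)C=O (formyl carbons; NMe2 groups of 2); water, O (aldehyde oxygens); phosphoryl chloride, O=P(Cl)(Cl)Cl (chloride counter-ions of 2)
Why: Vilsmeier–Haack formylation: the chloroiminium ion attacks the very electron-rich ring twice, the two iminium groups then deactivate it against a third attack, and aqueous work-up hydrolyses 2 to the dialdehyde.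

Step 2
Reactants: 3 2,4-diformylphloroglucinol; 4 butanoyl chloride
Product: 5 5-butanoyl-2,4,6-trihydroxybenzene-1,3-dicarbaldehyde
Conditions: TiCl4, ClCH2CH2Cl, 0 to 40 °C; then 1 M HCl
Reagents that add atoms: none
Why: Friedel–Crafts acylation at the single free ring carbon, which is ortho or para to all three hydroxyl groups and so stays nucleophilic despite the two chelated formyl groups; this is an established entry to 3,5-diformyl acylphloroglucinols.

Step 3
Reactants: 5 5-butanoyl-2,4,6-trihydroxybenzene-1,3-dicarbaldehyde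
Product: 6 2,4,6-tris(benzyloxy)-5-butanoylbenzene-1,3-dicarbaldehyde
Conditions: BnBr (4 equiv), K2CO3, DMF, 60 °C
Reagents that add atoms: benzyl bromide, BrCc1ccccc1
Why: Williamson etherification: the three chelated but acidic phenols are O-alkylated by the reactive benzylic bromide in a dipolar aprotic solvent, and every ring carbon is already substituted, which disfavours C-alkylation.

Step 4
Reactants: 6 2,4,6-tris(benzyloxy)-5-butanoylbenzene-1,3-dicarbaldehyde
Product: 7 1-[2,4,6-tris(benzyloxy)-3,5-bis(hydroxymethyl)phenyl]butan-1-one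
Conditions: NaBH4 (1.0 equiv), THF/EtOH, −40 °C; aq. NH4Cl
Reagents that add atoms: none
Why: Chemoselective borohydride reduction: the aldehydes are far more electrophilic than the aryl ketone, which is twisted out of conjugation and shielded by two ortho benzyloxy groups, so limiting hydride at low temperature should reduce only the formyl groups.

Step 5
Reactants: 7 1-[2,4,6-tris(benzyloxy)-3,5-bis(hydroxymethyl)phenyl]butan-1-one
Product: 8 1-[2,4,6-tris(benzyloxy)-3,5-bis(bromomethyl)phenyl]butan-1-one
Conditions: CBr4, PPh3, CH2Cl2, 0 °C; used at once without storage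
Reagents that add atoms: tetrabromomethane, BrC(Br)(Br)Br
Why: Appel reaction: each benzylic alkoxyphosphonium ion is displaced by bromide under neutral conditions that leave the benzyl ethers and the ketone untouched.

Step 6
Reactants: 8 1-[2,4,6-tris(benzyloxy)-3,5-bis(bromomethyl)phenyl]butan-1-one; 9 ethoxyacetylene (2.5 equiv)
Product: 12 1-[2,4,6-tris(benzyloxy)-3,5-bis(3-ethoxyprop-2-yn-1-yl)phenyl]butan-1-one, via lithium ethoxyacetylide 10 (not isolated), via (ethoxyethynyl)zinc bromide 11 (not isolated)
Conditions: 9 (2.5 equiv), n-BuLi (2.4 equiv), THF, −78 °C; ZnBr2 (2.5 equiv), −78 to 0 °C; then 8 (1 equiv), PdCl2(DPEphos) (5 mol% per C–Br; DPEphos = bis[2-(diphenylphosphino)phenyl] ether), THF, rt; Et3N-deactivated silica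
Reagents that add atoms: n-butyllithium, [Li]CCCC (lithium of 10); zinc bromide, Br[Zn]Br (zinc and bromine of 11)
Why: Twofold Negishi coupling of the bis(benzylic bromide) with two equivalents of the alkynylzinc halide: oxidative addition of zerovalent palladium into each C–Br bond, transmetalation from zinc and reductive elimination form the two CH2–C(sp) bonds and bring in both ethoxyethynyl units, and the weakly basic zinc acetylide should tolerate the enolisable ketone and not isomerise the product to an allene.

Step 7
Reactants: 13 2-methylpropanoyl chloride; 9 ethoxyacetylene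
Product: 15 3-ethoxy-4,4-dimethylcyclobut-2-en-1-one, via dimethylketene 14 (not isolated)
Conditions: Et3N, Et2O/MeCN, 0 °C to rt
Reagents that add atoms: none
Why: Dehydrochlorination gives dimethylketene, which adds to the ynol ether in a [2+2] cycloaddition with the ketene carbonyl carbon bonding to the unsubstituted alkyne carbon, the standard preparation of 3-alkoxycyclobutenones.

Step 8
Reactants: 12 1-[2,4,6-tris(benzyloxy)-3,5-bis(3-ethoxyprop-2-yn-1-yl)phenyl]butan-1-one; 15 3-ethoxy-4,4-dimethylcyclobut-2-en-1-one (3 equiv)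
Product: 19 1-[2,4,6-tris(benzyloxy)-3,5-bis[(2,4-diethoxy-5,5-dimethyl-6-oxocyclohexa-1,3-dien-1-yl)methyl]phenyl]butan-1-one, via vinylketene 16 (not isolated), via bis(alkenylcyclobutenone) 17 (not isolated), via bis(dienylketene) 18 (not isolated)
Conditions: PhMe, 80–90 °C, sealed tube; Et3N-deactivated silica
Reagents that add atoms: none
Why: Conrotatory 4π opening of 15 gives vinylketene 16, whose electrophilic ketene carbon bonds to the nucleophilic, arylmethyl-bearing carbon of each ynol ether in a [2+2] cycloaddition (forming C4–C5 and C6–C1 of each outer ring), and the resulting 4-alkenylcyclobutenone 17 opens again to dienylketene 18. Each six-membered ring then closes by thermal disrotatory 6π electrocyclisation of the ketene carbon onto the dimethyl-substituted diene terminus, re-forming C3–C4. The closest known reaction type is the Danheiser annulation of cyclobutenones with alkoxyalkynes, in the variant where a 4,4-dialkylcyclobutenone ends at a 6,6-dialkylcyclohexa-2,4-dienone because the quaternary carbon cannot tautomerise to a phenol; the closure is also the thermal reverse of the photochemical opening of such dienones. No stereocentre remains in 19, since the two ring CH centres of 17 are erased in the next ring opening. The step needs regioselectivity in the [2+2] event, secured by the polarity match between the ketene carbon and the β-carbon of the ynol ether, and it needs the cascade to outrun retro-ene loss of ethylene from the ethyl ynol ether, which the moderate temperature and the excess of 15 are meant to secure.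

Step 9
Reactants: 19 1-[2,4,6-tris(benzyloxy)-3,5-bis[(2,4-diethoxy-5,5-dimethyl-6-oxocyclohexa-1,3-dien-1-yl)methyl]phenyl]butan-1-one
Product: 20 1-[2,4,6-tris(benzyloxy)-3,5-bis[(2,4-dihydroxy-5,5-dimethyl-6-oxocyclohexa-1,3-dien-1-yl)methyl]phenyl]butan-1-one
Conditions: 2 M HCl, THF, 50 °C
Reagents that add atoms: water, O
Why: Acid-catalysed hydrolysis of the vinylogous ester enol ethers (protonation at carbon, addition of water, loss of ethanol) should give the enolised cyclic triketone of each outer ring, while aryl benzyl ethers are stable to dilute aqueous acid.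

Step 10
Reactants: 20 1-[2,4,6-tris(benzyloxy)-3,5-bis[(2,4-dihydroxy-5,5-dimethyl-6-oxocyclohexa-1,3-dien-1-yl)methyl]phenyl]butan-1-one; 4 butanoyl chloride (2.2 equiv)
Product: 22 1-[2,4,6-tris(benzyloxy)-3,5-bis[(5-butanoyl-2,4-dihydroxy-3,3-dimethyl-6-oxocyclohexa-1,4-dien-1-yl)methyl]phenyl]butan-1-one, via bis(enol butanoate) 21 (not isolated)
Conditions: Et3N, CH2Cl2, 0 °C; then DMAP (0.3 equiv), rt to 40 °C; dilute HCl work-up
Reagents that add atoms: none
Why: O-Acylation of each vinylogous acid followed by DMAP-catalysed O-to-C acyl migration (acylpyridinium–enolate ion pair), the standard route to 2-acylcyclohexane-1,3-diones, should place the butyryl group on the only unsubstituted ring carbon, where the product is held as a chelated enolised triketone.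

Step 11
Reactants: 22 1-[2,4,6-tris(benzyloxy)-3,5-bis[(5-butanoyl-2,4-dihydroxy-3,3-dimethyl-6-oxocyclohexa-1,4-dien-1-yl)methyl]phenyl]butan-1-one
Product: 23 CNP0287270.0
Conditions: H2 (1 atm), Pd/C, EtOAc, rt
Reagents that add atoms: none
Why: Catalytic hydrogenolysis should cleave the three aryl benzyl ethers under neutral conditions that do not reduce the chelated aryl ketone, the enolised triketones or the diarylmethane-type bridges.

**Compound list**

1 | phloroglucinol (benzene-1,3,5-triol) | Oc1cc(O)cc(O)c1 | starting material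
2 | 2,4-bis(dimethyliminiomethyl)phloroglucinol dichloride (Vilsmeier bis(iminium) salt) | C[N+](C)=Cc1c(O)cc(O)c(C=[N+](C)C)c1O.[Cl-].[Cl-] | intermediate
3 | 2,4-diformylphloroglucinol (2,4,6-trihydroxybenzene-1,3-dicarbaldehyde) | O=Cc1c(O)cc(O)c(C=O)c1O | intermediate
4 | butanoyl chloride | CCCC(=O)Cl | starting material
5 | 5-butanoyl-2,4,6-trihydroxybenzene-1,3-dicarbaldehyde | CCCC(=O)c1c(O)c(C=O)c(O)c(C=O)c1O | intermediate
6 | 2,4,6-tris(benzyloxy)-5-butanoylbenzene-1,3-dicarbaldehyde | CCCC(=O)c1c(OCc2ccccc2)c(C=O)c(OCc2ccccc2)c(C=O)c1OCc1ccccc1 | intermediate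
7 | 1-[2,4,6-tris(benzyloxy)-3,5-bis(hydroxymethyl)phenyl]butan-1-one | CCCC(=O)c1c(OCc2ccccc2)c(CO)c(OCc2ccccc2)c(CO)c1OCc1ccccc1 | intermediate
8 | 1-[2,4,6-tris(benzyloxy)-3,5-bis(bromomethyl)phenyl]butan-1-one | CCCC(=O)c1c(OCc2ccccc2)c(CBr)c(OCc2ccccc2)c(CBr)c1OCc1ccccc1 | intermediate
9 | ethoxyacetylene (ethoxyethyne) | CCOC#C | starting material
10 | lithium ethoxyacetylide | CCOC#C[Li] | intermediate
11 | (ethoxyethynyl)zinc bromide | CCOC#C[Zn]Br | intermediate
12 | 1-[2,4,6-tris(benzyloxy)-3,5-bis(3-ethoxyprop-2-yn-1-yl)phenyl]butan-1-one | CCCC(=O)c1c(OCc2ccccc2)c(CC#COCC)c(OCc2ccccc2)c(CC#COCC)c1OCc1ccccc1 | intermediate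
13 | 2-methylpropanoyl chloride (isobutyryl chloride) | CC(C)C(=O)Cl | starting material
14 | dimethylketene | CC(C)=C=O | intermediate
15 | 3-ethoxy-4,4-dimethylcyclobut-2-en-1-one | CCOC1=CC(=O)C1(C)C | intermediate
16 | 3-ethoxy-4-methylpenta-1,3-dien-1-one (vinylketene) | CCOC(C=C=O)=C(C)C | intermediate
17 | bis(alkenylcyclobutenone): each arm of 12 as a 2-(arylmethyl)-3-ethoxy-4-(1-ethoxy-2-methylprop-1-enyl)cyclobut-2-en-1-one; both configurations at the two ring CH carbons | CCCC(=O)c1c(OCc2ccccc2)c(CC2=C(OCC)C(C(OCC)=C(C)C)C2=O)c(OCc2ccccc2)c(CC2=C(OCC)C(C(OCC)=C(C)C)C2=O)c1OCc1ccccc1 | intermediate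
18 | bis(dienylketene): each arm as a 2-(arylmethyl)-3,5-diethoxy-6-methylhepta-1,3,5-trien-1-one with the ketene-bearing carbon and the alkenyl group cis on the central double bond | CCCC(=O)c1c(OCc2ccccc2)c(CC(=C=O)/C(OCC)=C\C(OCC)=C(C)C)c(OCc2ccccc2)c(CC(=C=O)/C(OCC)=C\C(OCC)=C(C)C)c1OCc1ccccc1 | intermediate
19 | 1-[2,4,6-tris(benzyloxy)-3,5-bis[(2,4-diethoxy-5,5-dimethyl-6-oxocyclohexa-1,3-dien-1-yl)methyl]phenyl]butan-1-one | CCCC(=O)c1c(OCc2ccccc2)c(CC2=C(OCC)C=C(OCC)C(C)(C)C2=O)c(OCc2ccccc2)c(CC2=C(OCC)C=C(OCC)C(C)(C)C2=O)c1OCc1ccccc1 | intermediate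
20 | 1-[2,4,6-tris(benzyloxy)-3,5-bis[(2,4-dihydroxy-5,5-dimethyl-6-oxocyclohexa-1,3-dien-1-yl)methyl]phenyl]butan-1-one | CCCC(=O)c1c(OCc2ccccc2)c(CC2=C(O)C=C(O)C(C)(C)C2=O)c(OCc2ccccc2)c(CC2=C(O)C=C(O)C(C)(C)C2=O)c1OCc1ccccc1 | intermediate
21 | bis(enol butanoate) of 20, drawn as the 4-butanoyloxy-2-hydroxy-5,5-dimethyl-6-oxocyclohexa-1,3-dien-1-yl isomer on each arm (positional isomers converge in the migration) | CCCC(=O)c1c(OCc2ccccc2)c(CC2=C(O)C=C(OC(=O)CCC)C(C)(C)C2=O)c(OCc2ccccc2)c(CC2=C(O)C=C(OC(=O)CCC)C(C)(C)C2=O)c1OCc1ccccc1 | intermediate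
22 | 1-[2,4,6-tris(benzyloxy)-3,5-bis[(5-butanoyl-2,4-dihydroxy-3,3-dimethyl-6-oxocyclohexa-1,4-dien-1-yl)methyl]phenyl]butan-1-one | CCCC(=O)C1=C(O)C(C)(C)C(O)=C(Cc2c(OCc3ccccc3)c(CC3=C(O)C(C)(C)C(O)=C(C(=O)CCC)C3=O)c(OCc3ccccc3)c(C(=O)CCC)c2OCc2ccccc2)C1=O | intermediate
23 | CNP0287270.0: 1-[3,5-bis[(5-butanoyl-2,4-dihydroxy-3,3-dimethyl-6-oxocyclohexa-1,4-dien-1-yl)methyl]-2,4,6-trihydroxyphenyl]butan-1-one; no stereocentre | CCCC(=O)C1=C(O)C(C)(C)C(O)=C(Cc2c(O)c(CC3=C(O)C(C)(C)C(O)=C(C(=O)CCC)C3=O)c(O)c(C(=O)CCC)c2O)C1=O | target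

**Step count and risks**

Total step count: 11. Longest linear sequence: 10 steps (steps 1–6 and 8–11 from phloroglucinol); step 7 is a one-step branch.

Most likely to fail, step 8. The donor-substituted, 4,4-disubstituted cyclobutenone may open too slowly at temperatures the ethyl ynol ether tolerates. Retro-ene fragmentation of the ynol ether, ketene dimerisation or reaction of only one arm could then outpace the double annulation. The fallback sets out from dibromide 8 and brings the outer rings in preformed. Commercial 2,4,6-trihydroxyacetophenone is gem-dimethylated (MeI, NaOMe, MeOH) to acetylfilicinic acid F1. F1 is deacetylated in hot aqueous H2SO4 to filicinic acid F2. An excess of the monosodium salt of F2 (NaOMe, MeOH, 0 °C to rt) is then C-benzylated by 8 at one of its two equivalent nucleophilic ring carbons. This should give 20 directly, and the route is rejoined at step 10.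

Second, step 6. The doubly ortho-alkoxylated benzylic bromide may ionise and decompose in the presence of zinc halide. Oxidative addition at the hindered benzylic carbon may also be slow enough for homocoupling, for coupling at only one of the two arms, or for attack of the acetylide on the ketone, to compete. The fallback sets out from 3 and postpones the ketone, so that the propargylic bonds can be made by plain SN2 chemistry. Compound 3 is brominated at its free ring carbon (NBS, MeCN, 0 °C) to 5-bromo-2,4,6-trihydroxybenzene-1,3-dicarbaldehyde F3. F3 is benzylated (BnBr, K2CO3, DMF) to 2,4,6-tris(benzyloxy)-5-bromobenzene-1,3-dicarbaldehyde F4. F4 is reduced (NaBH4) to [2,4,6-tris(benzyloxy)-5-bromo-1,3-phenylene]dimethanol F5, which is converted (CBr4, PPh3) into 1,3,5-tris(benzyloxy)-2-bromo-4,6-bis(bromomethyl)benzene F6. The two benzylic bromides of F6 are displaced by an excess of lithium ethoxyacetylide 10 (THF/DMPU, −78 to 0 °C), no carbonyl group being present, to give 1,3,5-tris(benzyloxy)-2-bromo-4,6-bis(3-ethoxyprop-2-yn-1-yl)benzene F7. Bromine–lithium exchange (n-BuLi, THF, −78 °C) and acylation of the aryllithium with N-methoxy-N-methylbutanamide should then give 12, where the route is rejoined.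

Third, step 10. The O-to-C acyl migration may stall on one of the two rings, or the acyl group may be lost again by retro-Claisen cleavage, leaving mixtures of enol esters and mono-acylated material. The fallback sets out from 20 and reverses the order of the last two operations. Hydrogenolysis (H2, Pd/C, EtOAc) gives 1-[3,5-bis[(2,4-dihydroxy-5,5-dimethyl-6-oxocyclohexa-1,3-dien-1-yl)methyl]-2,4,6-trihydroxyphenyl]butan-1-one F8. Friedel–Crafts C-butyrylation of F8 with butanoyl chloride 4 and AlCl3 in nitrobenzene is the classical conversion of filicinic acids into acylfilicinic acids. It can occur only on the two outer rings because ring A has no free carbon, and any phenyl esters are cleaved on mild basic work-up. This should give 23 directly.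

Further compounds
F1 | step 8 | acetylfilicinic acid (2-acetyl-3,5-dihydroxy-4,4-dimethylcyclohexa-2,5-dien-1-one) | CC(=O)C1=C(O)C(C)(C)C(O)=CC1=O
F2 | step 8 | filicinic acid (3,5-dihydroxy-4,4-dimethylcyclohexa-2,5-dien-1-one) | CC1(C)C(O)=CC(=O)C=C1O
F3 | step 6 | 5-bromo-2,4,6-trihydroxybenzene-1,3-dicarbaldehyde | O=Cc1c(O)c(Br)c(O)c(C=O)c1O
F4 | step 6 | 2,4,6-tris(benzyloxy)-5-bromobenzene-1,3-dicarbaldehyde | O=Cc1c(OCc2ccccc2)c(Br)c(OCc2ccccc2)c(C=O)c1OCc1ccccc1
F5 | step 6 | [2,4,6-tris(benzyloxy)-5-bromo-1,3-phenylene]dimethanol | OCc1c(OCc2ccccc2)c(Br)c(OCc2ccccc2)c(CO)c1OCc1ccccc1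
F6 | step 6 | 1,3,5-tris(benzyloxy)-2-bromo-4,6-bis(bromomethyl)benzene | BrCc1c(OCc2ccccc2)c(Br)c(OCc2ccccc2)c(CBr)c1OCc1ccccc1
F7 | step 6 | 1,3,5-tris(benzyloxy)-2-bromo-4,6-bis(3-ethoxyprop-2-yn-1-yl)benzene | CCOC#CCc1c(OCc2ccccc2)c(Br)c(OCc2ccccc2)c(CC#COCC)c1OCc1ccccc1
F8 | step 10 | 1-[3,5-bis[(2,4-dihydroxy-5,5-dimethyl-6-oxocyclohexa-1,3-dien-1-yl)methyl]-2,4,6-trihydroxyphenyl]butan-1-one | CCCC(=O)c1c(O)c(CC2=C(O)C=C(O)C(C)(C)C2=O)c(O)c(CC2=C(O)C=C(O)C(C)(C)C2=O)c1O
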